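**Plan**

1. The target is an achiral 17-membered bis(bibenzyl) diether. Ring A = 3-aryloxy-4,5-dihydroxyphenyl, ring B = para-phenylene, ring C = 2-aryloxy-3,4-dihydroxyphenyl, ring D = ortho-phenylene. It is carried as its tetramethyl ether.
2. Cuts, in order: the four O–CH3 bonds; a C–B helper bond on the B–C bridge; then, in one event, the bond from C-4 of ring B to its CH2 and the bond from the next CH2 to C-1 of ring C (a vinyl unit falls out); then the A–D ethylene bridge (Wittig C=C); last the two diaryl ether C–O bonds.
3. Enabling feature: the B–C bridge is a bare CH2–CH2 between C-4 of ring B (unhindered, para to the ether oxygen, an aryl group that migrates readily from boron) and C-1 of ring C (the only halogen-bearing carbon of the open-chain precursor). A vinyl group can therefore be inserted between an aryl–boron and an aryl–bromine bond by a 1,2-metallate shift.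
4. Forward: A–O–B ether and borylation of ring B; C–O–D ether; A–CH2CH2–D bridge; then three components (boronate 12, vinylmagnesium bromide, the internal aryl bromide) are joined and the 17-membered ring closes as ring B moves from boron to carbon; protodeboronation; demethylation.
5. Stereochemistry: the target has no stereocentre. The E/Z mixture of step 6 and the racemic C–B centre of step 8 are erased in steps 7 and 9.

Key step: step 8

Remark on the chemistry: 6-bromo-2,3-dimethoxyphenol (5) is taken as a purchasable building block.

**Route**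

Step 1
Reactants: 1 3-hydroxy-4,5-dimethoxybenzaldehyde; 2 (4-bromophenyl)boronic acid
Product: 3 3-(4-bromophenoxy)-4,5-dimethoxybenzaldehyde
Conditions: 2 (2 equiv), Cu(OAc)2 (20 mol %), pyridine, 4 Å MS, CH2Cl2, O2 (1 atm), rt
Reagents that add atoms: none
Why: Chan–Lam–Evans oxidative O-arylation, in which the boronic acid hands its aryl group to copper and C–O reductive elimination from the copper aryl phenoxide should give the diaryl ether at room temperature, where the C–Br bond and the aldehyde are inert.

Step 2
Reactants: 3 3-(4-bromophenoxy)-4,5-dimethoxybenzaldehyde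
Product: 4 3,4-dimethoxy-5-[4-(4,4,5,5-tetramethyl-1,3,2-dioxaborolan-2-yl)phenoxy]benzaldehyde
Conditions: B2pin2 (1.2 equiv), PdCl2(dppf) (3 mol %; dppf = 1,1'-bis(diphenylphosphino)ferrocene), KOAc, dioxane, 85 °C
Reagents that add atoms: bis(pinacolato)diboron, CC1(C)OB(OC1(C)C)B1OC(C)(C)C(C)(C)O1
Why: Miyaura borylation (oxidative addition of zerovalent palladium into the C–Br bond, acetate-assisted transmetalation with the diboron reagent, reductive elimination), in which the weak base KOAc spares the aldehyde and suppresses biaryl coupling.

Step 3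
Reactants: 5 6-bromo-2,3-dimethoxyphenol; 6 2-fluorobenzaldehyde
Product: 7 2-(6-bromo-2,3-dimethoxyphenoxy)benzaldehyde
Conditions: Cs2CO3 (1.5 equiv), DMF, 110 °C
Reagents that add atoms: none
Why: Nucleophilic aromatic substitution by addition–elimination, in which the ortho-formyl group stabilises the Meisenheimer adduct and fluoride leaves, whereas the C–Br bond on the electron-rich ring of 5 is no SNAr site.

Step 4
Reactants: 7 2-(6-bromo-2,3-dimethoxyphenoxy)benzaldehyde
Product: 8 [2-(6-bromo-2,3-dimethoxyphenoxy)phenyl]methanol
Conditions: NaBH4, MeOH/THF, 0 °C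
Reagents that add atoms: none
Why: Hydride reduction of the aryl aldehyde to the benzylic alcohol, with aryl bromide and ethers inert to NaBH4.

Step 5
Reactants: 8 [2-(6-bromo-2,3-dimethoxyphenoxy)phenyl]methanol
Product: 9 [2-(6-bromo-2,3-dimethoxyphenoxy)benzyl]triphenylphosphonium bromide
Conditions: Ph3P·HBr (1.1 equiv), MeCN, reflux
Reagents that add atoms: triphenylphosphine hydrobromide, [PH+](c1ccccc1)(c1ccccc1)c1ccccc1.[Br-]
Why: Direct conversion of a benzylic alcohol into its phosphonium salt (nucleophilic substitution), in which HBr ionises the ortho-aryloxy-stabilised benzylic C–O bond and triphenylphosphine captures the benzylic carbon, leaving aryl bromide and methyl ethers untouched.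

Step 6
Reactants: 9 [2-(6-bromo-2,3-dimethoxyphenoxy)benzyl]triphenylphosphonium bromide; 4 3,4-dimethoxy-5-[4-(4,4,5,5-tetramethyl-1,3,2-dioxaborolan-2-yl)phenoxy]benzaldehyde
Product: 11 2-[4-[5-[2-[2-(6-bromo-2,3-dimethoxyphenoxy)phenyl]ethenyl]-2,3-dimethoxyphenoxy]phenyl]-4,4,5,5-tetramethyl-1,3,2-dioxaborolane (E/Z mixture), via phosphonium ylide 10 (not isolated)
Conditions: K2CO3 (3 equiv), 18-crown-6 (cat.), CH2Cl2, reflux
Reagents that add atoms: none
Why: Wittig olefination with a semi-stabilised benzylic ylide under solid–liquid phase-transfer conditions that leave the pinacol boronate and the C–Br bond intact; the alkene geometry is not controlled and need not be, since the double bond is saturated in step 7.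

Step 7
Reactants: 11 the E/Z stilbene boronate from step 6
Product: 12 2-[4-[5-[2-[2-(6-bromo-2,3-dimethoxyphenoxy)phenyl]ethyl]-2,3-dimethoxyphenoxy]phenyl]-4,4,5,5-tetramethyl-1,3,2-dioxaborolane (open-chain precursor: Bpin on C-4 of ring B; Br on C-1 of ring C)
Conditions: TsNHNH2 (excess, in portions), NaOAc, DME/H2O, 85 °C
Reagents that add atoms: none
Why: Diimide reduction, a concerted syn transfer of two hydrogens from HN=NH to the C=C bond, chosen because it cannot cleave the C–Br or the C–B bond as hydrogenation over palladium might.

Step 8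
Reactants: 12 the open-chain bromo boronate from step 7; 13 vinylmagnesium bromide
Product: 15 macrocyclic boronic ester (17-membered ring; rings A to D joined as in the target; four OMe groups; bridge ring B–CH(Bpin)–CH2–ring C; racemic), via vinylboron ate complex 14 (not isolated)
Conditions: 13 (1.05 equiv), NaOTf (3 equiv), THF, 0 °C to rt; then added over 12 h to Pd(OAc)2 (5 mol %), MandyPhos ligand 1,1'-bis[bis(4-methoxy-3,5-dimethylphenyl)phosphino]-2,2'-bis[α-(dimethylamino)benzyl]ferrocene (6 mol %), THF, 60 °C, final 2 mM
Reagents that add atoms: none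
Why: Proposed new method: the Grignard reagent 13 adds to the boron atom of 12 to give the four-coordinate ate complex 14, zerovalent palladium inserts into the only C–Br bond (C-1 of ring C), and when the resulting cationic arylpalladium centre (divalent palladium) binds the vinyl group of the same molecule, ring B shifts from boron to the boron-bound vinyl carbon anti to the metal (1,2-metallate rearrangement), which forms the bond from C-4 of ring B to the bridge carbon and at the same time closes an 18-membered palladacycle. Alkyl–aryl reductive elimination then joins the terminal vinyl carbon to C-1 of ring C, contracts the palladacycle to the 17-membered carbocycle and returns zerovalent palladium. The closest known reaction type is the intermolecular palladium-catalysed conjunctive cross-coupling of aryl(vinyl)boron ate complexes with aryl bromides or triflates in the presence of NaOTf, which gives 1,2-diarylethyl boronic esters; a version in which the electrophile is tethered to the migrating aryl group, so that a large ring closes, has not been shown. Mode of closure: a macrocyclisation in which both vinyl carbons become ring members (endo mode), with anti addition of ring B and palladium across the vinyl group. The one new stereocentre (the CH–B carbon) would be set by the ligand relative to the alkene face that palladium binds, but its configuration is immaterial (racemic ligand suffices) because step 9 replaces boron by hydrogen. The step needs metallate shift in preference to direct Suzuki-type transfer of vinyl or aryl from boron, and ring closure in preference to chain growth: the first is secured by the saturated boron centre carrying an unhindered, electron-rich migrating ring (C-4 of ring B, para to the ether oxygen) and by the wide-bite-angle bisphosphine, the second by slow addition to the catalyst, and no positional alternative exists because 12 holds one C–Br bond and one boron atom only.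

Step 9
Reactants: 15 the macrocyclic boronic ester from step 8
Product: 16 macrocyclic tetramethyl ether (the target with OMe in place of each of the four OH groups)
Conditions: Bu4NF·3H2O (3 equiv), toluene, 90 °C
Reagents that add atoms: none
Why: Fluoride-promoted protodeboronation of a secondary benzylic pinacol boronic ester, in which fluoride forms the boron ate complex and the benzylic C–B bond is protonated by the water of hydration, so that the boron helper and the stereocentre disappear together.

Step 10
Reactants: 16 the macrocyclic tetramethyl ether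
Product: 17 target macrocycle (ring A C-1–CH2CH2–ring D C-2; ring D C-1–O–ring C C-2; ring C C-1–CH2CH2–ring B C-4; ring B C-1–O–ring A C-3; OH on C-4 and C-5 of ring A and on C-3 and C-4 of ring C)
Conditions: BBr3 (10 equiv), CH2Cl2, −78 °C to rt; then MeOH/H2O, 0 °C
Reagents that add atoms: none
Why: Lewis acid cleavage of aryl methyl ethers, in which BBr3 binds each methoxy oxygen, bromide removes the methyl group by SN2 and aqueous work-up hydrolyses the aryl borates to the two catechols, while the diaryl ethers offer no sp3 carbon for attack and should survive.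

**Compound list**

1 | 3-hydroxy-4,5-dimethoxybenzaldehyde | COc1cc(C=O)cc(O)c1OC | starting material
2 | (4-bromophenyl)boronic acid | OB(O)c1ccc(Br)cc1 | starting material
3 | 3-(4-bromophenoxy)-4,5-dimethoxybenzaldehyde | COc1cc(C=O)cc(Oc2ccc(Br)cc2)c1OC | intermediate
4 | 3,4-dimethoxy-5-[4-(4,4,5,5-tetramethyl-1,3,2-dioxaborolan-2-yl)phenoxy]benzaldehyde | COc1cc(C=O)cc(Oc2ccc(cc2)B2OC(C)(C)C(C)(C)O2)c1OC | intermediate
5 | 6-bromo-2,3-dimethoxyphenol | COc1ccc(Br)c(O)c1OC | starting material
6 | 2-fluorobenzaldehyde | O=Cc1ccccc1F | starting material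
7 | 2-(6-bromo-2,3-dimethoxyphenoxy)benzaldehyde | COc1ccc(Br)c(Oc2ccccc2C=O)c1OC | intermediate
8 | [2-(6-bromo-2,3-dimethoxyphenoxy)phenyl]methanol | COc1ccc(Br)c(Oc2ccccc2CO)c1OC | intermediate
9 | [2-(6-bromo-2,3-dimethoxyphenoxy)benzyl]triphenylphosphonium bromide | COc1ccc(Br)c(Oc2ccccc2C[P+](c2ccccc2)(c2ccccc2)c2ccccc2)c1OC.[Br-] | intermediate
10 | [2-(6-bromo-2,3-dimethoxyphenoxy)benzylidene]triphenylphosphorane (ylide) | COc1ccc(Br)c(Oc2ccccc2C=P(c2ccccc2)(c2ccccc2)c2ccccc2)c1OC | intermediate (not isolated)
11 | 2-[4-[5-[2-[2-(6-bromo-2,3-dimethoxyphenoxy)phenyl]ethenyl]-2,3-dimethoxyphenoxy]phenyl]-4,4,5,5-tetramethyl-1,3,2-dioxaborolane, E/Z mixture | COc1ccc(Br)c(Oc2ccccc2C=Cc2cc(OC)c(OC)c(Oc3ccc(cc3)B3OC(C)(C)C(C)(C)O3)c2)c1OC | intermediate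
12 | 2-[4-[5-[2-[2-(6-bromo-2,3-dimethoxyphenoxy)phenyl]ethyl]-2,3-dimethoxyphenoxy]phenyl]-4,4,5,5-tetramethyl-1,3,2-dioxaborolane | COc1ccc(Br)c(Oc2ccccc2CCc2cc(OC)c(OC)c(Oc3ccc(cc3)B3OC(C)(C)C(C)(C)O3)c2)c1OC | intermediate
13 | vinylmagnesium bromide | C=C[Mg]Br | starting material
14 | bromomagnesium ethenyl(pinacolato)arylborate formed from 12 and 13 (ate complex) | Br[Mg+].C=C[B-]1(OC(C)(C)C(C)(C)O1)c1ccc(Oc2cc(CCc3ccccc3Oc3c(Br)ccc(OC)c3OC)cc(OC)c2OC)cc1 | intermediate (not isolated)
15 | macrocyclic boronic ester: tetramethyl ether skeleton with a 4,4,5,5-tetramethyl-1,3,2-dioxaborolan-2-yl group on the bridge carbon attached to ring B, racemic | COc1cc2cc(c1OC)Oc1ccc(cc1)C(B1OC(C)(C)C(C)(C)O1)Cc1ccc(OC)c(OC)c1Oc1ccccc1CC2 | intermediate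
16 | macrocyclic tetramethyl ether of the target | COc1cc2cc(c1OC)Oc1ccc(cc1)CCc1ccc(OC)c(OC)c1Oc1ccccc1CC2 | intermediate
17 | target macrocycle (achiral) | Oc1cc2cc(c1O)Oc1ccc(cc1)CCc1ccc(O)c(O)c1Oc1ccccc1CC2 | target

**Summary**

Total step count: 10.
Longest linear sequence: 8 steps (steps 3 to 10, from 5 and 6).

**Steps most likely to fail**

1. Step 8 (Proposed new method). What may go wrong: direct transfer of the vinyl or the aryl group from boron to palladium (Suzuki-type coupling) instead of the metallate shift, β-hydride elimination before reductive elimination, or intermolecular coupling to oligomers. Fallback with known chemistry (iterative B-alkyl Suzuki–Miyaura coupling; sets out from 3 and comes back at 16): methylenation of 3 (Ph3PCH3Br, KOtBu, THF, 0 °C) should give the styrene 1-(4-bromophenoxy)-5-ethenyl-2,3-dimethoxybenzene F1, and 9-BBN (THF, rt) its anti-Markovnikov adduct 9-[2-[3-(4-bromophenoxy)-4,5-dimethoxyphenyl]ethyl]-9-borabicyclo[3.3.1]nonane F2, which is not isolated. Separately, 2-iodophenol and 2-fluoro-3,4-dimethoxybenzaldehyde (Cs2CO3, DMF, 110 °C, SNAr) should give 2-(2-iodophenoxy)-3,4-dimethoxybenzaldehyde F3. Coupling of the borane with this iodide at room temperature (PdCl2(dppf), K3PO4, DMF/H2O), where the C–I bond reacts ahead of the C–Br bond, should give 2-[2-[2-[3-(4-bromophenoxy)-4,5-dimethoxyphenyl]ethyl]phenoxy]-3,4-dimethoxybenzaldehyde F4. Methylenation as before should give 1-[2-[2-[3-(4-bromophenoxy)-4,5-dimethoxyphenyl]ethyl]phenoxy]-6-ethenyl-2,3-dimethoxybenzene F5, and 9-BBN its B-alkyl-9-borabicyclo[3.3.1]nonane F6, not isolated. PdCl2(dppf), AsPh3, Cs2CO3, DMF/THF/H2O, 60 °C at 2 mM then closes the same bond (C-4 of ring B to the bridge CH2) by intramolecular B-alkyl Suzuki–Miyaura coupling and gives 16 directly, so that steps 2 to 9 are not needed.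

2. Step 9. What may go wrong: slow protonation of the C–B bond, because the electron-rich ring B disfavours the carbanion-like transition state, with competing air oxidation of the boronate. Fallback (oxidation then deoxygenation; sets out from 15 and comes back at 16): NaBO3·4H2O, THF/H2O, rt should oxidise the C–B bond to give the macrocyclic benzylic alcohol F7; Et3SiH, CF3CO2H, CH2Cl2, 0 °C (ionic hydrogenation through the para-aryloxybenzyl cation) should then give 16.

3. Step 3. What may go wrong: slow attack of the doubly ortho-substituted phenoxide, with base-induced degradation of the aldehyde at the temperature needed. Fallback (copper-catalysed coupling instead of SNAr; sets out from 5 and comes back at 7): Ullmann-type O-arylation of 5 with 2-iodobenzaldehyde (CuI, picolinic acid, K3PO4, DMSO, 90 °C), in which the C–I bond reacts and the hindered C–Br bond of 5 is left, should give 7 directly; it makes no compound outside the list (F0).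

**Further compounds**

F1 | step 8 | 1-(4-bromophenoxy)-5-ethenyl-2,3-dimethoxybenzene | COc1cc(C=C)cc(Oc2ccc(Br)cc2)c1OC
F2 | step 8 | 9-[2-[3-(4-bromophenoxy)-4,5-dimethoxyphenyl]ethyl]-9-borabicyclo[3.3.1]nonane (not isolated) | COc1cc(CCB2C3CCCC2CCC3)cc(Oc2ccc(Br)cc2)c1OC
F3 | step 8 | 2-(2-iodophenoxy)-3,4-dimethoxybenzaldehyde | COc1ccc(C=O)c(Oc2ccccc2I)c1OC
F4 | step 8 | 2-[2-[2-[3-(4-bromophenoxy)-4,5-dimethoxyphenyl]ethyl]phenoxy]-3,4-dimethoxybenzaldehyde | COc1ccc(C=O)c(Oc2ccccc2CCc2cc(OC)c(OC)c(Oc3ccc(Br)cc3)c2)c1OC
F5 | step 8 | 1-[2-[2-[3-(4-bromophenoxy)-4,5-dimethoxyphenyl]ethyl]phenoxy]-6-ethenyl-2,3-dimethoxybenzene | COc1ccc(C=C)c(Oc2ccccc2CCc2cc(OC)c(OC)c(Oc3ccc(Br)cc3)c2)c1OC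
F6 | step 8 | B-alkyl-9-borabicyclo[3.3.1]nonane from F5 (not isolated) | COc1ccc(CCB2C3CCCC2CCC3)c(Oc2ccccc2CCc2cc(OC)c(OC)c(Oc3ccc(Br)cc3)c2)c1OC
F7 | step 9 | macrocyclic benzylic alcohol (OH on the bridge carbon attached to ring B, racemic) | COc1cc2cc(c1OC)Oc1ccc(cc1)C(O)Cc1ccc(OC)c(OC)c1Oc1ccccc1CC2
F0 | step 3 | none | none
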